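Cuts: first the phenol O–Si bond of a protected precursor. Then the two ArCH2–CH=CMe2 bonds of ring A, at C2 (between C1–OH and C3–OMe) and at C4 (between C3–OMe and the styryl-bearing C5).
Enabling feature: each prenyl group is a benzylic CH2 on ring A bonded to an alkenyl CH whose far end carries two identical methyl groups. Each CH2–CH bond can therefore be made from a benzylic chloride and 1-bromo-2-methylprop-1-ene, two electrophiles, with no alkene geometry to control.
The bis(chloromethyl)arene is traced to a 2,4-dihydroxyisophthalate. Its ring A is cut [3+3] into C2–C4 of dimethyl 3-oxopentanedioate and C1–C3 of a styrylpropiolate, which is itself cut at its C(sp)–C(sp2) bond.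
Forward: Sonogashira coupling, Michael–Dieckmann annulation (ring A, the only ring made; ring B is bought), silylation of the open phenol, methylation of the flanked phenol, ester reduction, chlorination, twofold coupling, desilylation.
Stereochemistry: there is no stereocentre. The one stereo-element, the E stilbene alkene, is bought with (E)-β-bromostyrene and carried through by a stereoretentive coupling.

Key step: step 7

Assumption: geometrically pure commercial (E)-β-bromostyrene is used, because step 1 transfers its geometry unchanged to every later compound.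

Step 1
Reactants: 1 methyl propiolate; 2 (E)-β-bromostyrene
Product: 3 methyl (E)-5-phenylpent-4-en-2-ynoate
Conditions: PdCl2(PPh3)2 (2 mol %), CuI (4 mol %), K2CO3, THF, 60 °C, 1 in excess and added in portions
Reagents that add atoms: none
Why: Sonogashira coupling of an alkenyl bromide proceeds with retention of the E geometry, and an inorganic base in place of an amine avoids aza-Michael addition to the propiolate.

Step 2
Reactants: 3 methyl (E)-5-phenylpent-4-en-2-ynoate; 4 dimethyl 3-oxopentanedioate
Product: 6 dimethyl 2,4-dihydroxy-6-[(E)-2-phenylethenyl]benzene-1,3-dicarboxylate, via Michael adduct 5 (not isolated)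
Conditions: NaH (2.2 equiv), THF, 0 °C to reflux; then 1 M HCl
Reagents that add atoms: none
Why: In this tandem Michael addition–Dieckmann condensation, a known route from 2-alkynoates to 6-substituted 2,4-dihydroxyisophthalates, the sodium enolate of 4 adds to the alkyne β-carbon of 3, the second active methylene acylates on the former ynoate ester (6-exo-trig), and loss of methanol with enolisation to the arene makes the sequence irreversible.

Step 3
Reactants: 6 dimethyl 2,4-dihydroxy-6-[(E)-2-phenylethenyl]benzene-1,3-dicarboxylate
Product: 7 dimethyl 2-hydroxy-6-[(E)-2-phenylethenyl]-4-[tri(propan-2-yl)silyloxy]benzene-1,3-dicarboxylate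
Conditions: TIPSOTf (1.05 equiv), 2,6-lutidine, CH2Cl2, −20 to 0 °C
Reagents that add atoms: triisopropylsilyl trifluoromethanesulfonate, CC(C)[Si](C(C)C)(C(C)C)OS(=O)(=O)C(F)(F)F
Why: This is a sterically controlled site-selective phenol silylation, since O4 has a free ortho C–H whereas O2 is walled in by two ester groups, so the bulky silyl electrophile in near-stoichiometric amount should reach only O4.

Step 4
Reactants: 7 dimethyl 2-hydroxy-6-[(E)-2-phenylethenyl]-4-[tri(propan-2-yl)silyloxy]benzene-1,3-dicarboxylate
Product: 8 dimethyl 2-methoxy-6-[(E)-2-phenylethenyl]-4-[tri(propan-2-yl)silyloxy]benzene-1,3-dicarboxylate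
Conditions: MeOH, PPh3, DIAD, THF, 0 °C to rt
Reagents that add atoms: methanol, CO
Why: In this Mitsunobu etherification the acidic, doubly ester-flanked phenol protonates the betaine and its phenoxide attacks the unhindered methyl of the methoxyphosphonium ion, all under neutral conditions that spare the ester-activated aryl silyl ether.

Step 5
Reactants: 8 dimethyl 2-methoxy-6-[(E)-2-phenylethenyl]-4-[tri(propan-2-yl)silyloxy]benzene-1,3-dicarboxylate
Product: 9 [3-(hydroxymethyl)-2-methoxy-6-[(E)-2-phenylethenyl]-4-[tri(propan-2-yl)silyloxy]phenyl]methanol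
Conditions: iBu2AlH (6 equiv), CH2Cl2, −78 to 0 °C; aq. potassium sodium tartrate
Reagents that add atoms: none
Why: In this hydride reduction of esters to primary alcohols, excess iBu2AlH takes both di-ortho-substituted benzoates down, the stilbene is inert at or below 0 °C, and the weakly nucleophilic aluminium alkoxides in a non-coordinating solvent disfavour silyl migration from the neighbouring phenol oxygen.

Step 6
Reactants: 9 [3-(hydroxymethyl)-2-methoxy-6-[(E)-2-phenylethenyl]-4-[tri(propan-2-yl)silyloxy]phenyl]methanol
Product: 11 [2,4-bis(chloromethyl)-3-methoxy-5-[(E)-2-phenylethenyl]phenoxy]tri(propan-2-yl)silane, via bis(methanesulfonate) 10 (not isolated)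
Conditions: MsCl (2.6 equiv), Et3N (3 equiv), CH2Cl2, 0 °C to rt; cold aq. NaHCO3 wash, used crude
Reagents that add atoms: methanesulfonyl chloride, CS(=O)(=O)Cl
Why: This is sulfonylation with in situ chloride displacement, in which mesylates of benzylic alcohols bearing ortho or para oxygen donors are displaced by the liberated chloride as they form, and only water-soluble by-products arise, so the labile dichloride needs no chromatography.

Step 7
Reactants: 11 [2,4-bis(chloromethyl)-3-methoxy-5-[(E)-2-phenylethenyl]phenoxy]tri(propan-2-yl)silane; 12 1-bromo-2-methylprop-1-ene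
Product: 15 [3-methoxy-2,4-bis(3-methylbut-2-enyl)-5-[(E)-2-phenylethenyl]phenoxy]tri(propan-2-yl)silane, via 4-prenyl monochloride 13 (not isolated), via 2-prenyl monochloride 14 (not isolated)
Conditions: NiBr2(dme) (20 mol %), 4,4'-di-tert-butyl-2,2'-bipyridine (24 mol %), 12 (5 equiv), nBu4NPF6 (0.1 M), DMA, undivided cell, Zn anode, RVC cathode, constant current, ca. 5 F/mol, rt, 11 added slowly by syringe pump
Reagents that add atoms: none
Why: Electrons delivered at the cathode take the divalent nickel–bipyridine precatalyst down to low-valent nickel; the zerovalent form inserts into the C–Br bond of 12 to give a divalent alkenylnickel bromide, while the monovalent form pulls chlorine off a CH2Cl group and releases a benzylic radical. Capture of that radical gives a trivalent benzyl(alkenyl)nickel species whose reductive elimination forges the CH2–CH bond, the cycle repeats on monochloride 13 or 14, and zinc dissolving from the anode balances the charge and takes up the halides. The closest known reaction type is the nickel-catalysed reductive and electroreductive cross-electrophile coupling of benzyl chlorides with alkenyl bromides, run here at two independent, meta-related sites of one arene. No ring closes and no stereocentre forms, and the CMe2 terminus leaves no alkene geometry to lose. The step needs cross-coupling to beat benzylic dimerisation, which is secured by the different activation modes of the partners (two-electron at C(sp2)–Br, one-electron at benzylic C–Cl), by excess 12 with slow addition of 11, and by the two ortho substituents at each benzylic carbon, which slow radical–radical combination. It also needs an untouched stilbene: the catalyst turns over at a potential far less negative than direct reduction of a stilbene or a benzyl chloride requires, 5-endo attack of the C4 benzylic radical on the adjacent styryl group is geometrically disfavoured, and any benzylzinc formed at the zinc surface would be drawn to the same product by transmetalation to nickel.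

Step 8
Reactants: 15 [3-methoxy-2,4-bis(3-methylbut-2-enyl)-5-[(E)-2-phenylethenyl]phenoxy]tri(propan-2-yl)silane
Product: 16 chiricanine C, 3-methoxy-2,4-bis(3-methylbut-2-enyl)-5-[(E)-2-phenylethenyl]phenol
Conditions: nBu4NF (1.1 equiv), AcOH (1.1 equiv), THF, 0 °C
Reagents that add atoms: none
Why: In this fluoride-induced desilylation the strong Si–F bond drives cleavage of the aryl silyl ether and the acetic acid buffer protonates the phenoxide at once, so neither the prenyl groups nor the stilbene is touched.

Compound list
1 | methyl propiolate | C#CC(=O)OC | starting material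
2 | (E)-β-bromostyrene, [(E)-2-bromoethenyl]benzene | Br/C=C/c1ccccc1 | starting material
3 | methyl (E)-5-phenylpent-4-en-2-ynoate | COC(=O)C#C/C=C/c1ccccc1 | intermediate
4 | dimethyl 3-oxopentanedioate | COC(=O)CC(=O)CC(=O)OC | starting material
5 | dimethyl 2-[(1E,3Z)-5-methoxy-5-oxo-1-phenylpenta-1,3-dien-3-yl]-3-oxopentanedioate (Michael adduct, enolisable CH, present as sodium enolate) | COC(=O)CC(=O)C(C(=O)OC)/C(/C=C/c1ccccc1)=C\C(=O)OC | intermediate
6 | dimethyl 2,4-dihydroxy-6-[(E)-2-phenylethenyl]benzene-1,3-dicarboxylate | COC(=O)c1c(O)c(C(=O)OC)c(O)cc1/C=C/c1ccccc1 | intermediate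
7 | dimethyl 2-hydroxy-6-[(E)-2-phenylethenyl]-4-[tri(propan-2-yl)silyloxy]benzene-1,3-dicarboxylate | COC(=O)c1c(O)c(C(=O)OC)c(O[Si](C(C)C)(C(C)C)C(C)C)cc1/C=C/c1ccccc1 | intermediate
8 | dimethyl 2-methoxy-6-[(E)-2-phenylethenyl]-4-[tri(propan-2-yl)silyloxy]benzene-1,3-dicarboxylate | COC(=O)c1c(OC)c(C(=O)OC)c(O[Si](C(C)C)(C(C)C)C(C)C)cc1/C=C/c1ccccc1 | intermediate
9 | [3-(hydroxymethyl)-2-methoxy-6-[(E)-2-phenylethenyl]-4-[tri(propan-2-yl)silyloxy]phenyl]methanol | OCc1c(OC)c(CO)c(O[Si](C(C)C)(C(C)C)C(C)C)cc1/C=C/c1ccccc1 | intermediate
10 | bis(methanesulfonate) of diol 9 | CS(=O)(=O)OCc1c(OC)c(COS(C)(=O)=O)c(O[Si](C(C)C)(C(C)C)C(C)C)cc1/C=C/c1ccccc1 | intermediate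
11 | [2,4-bis(chloromethyl)-3-methoxy-5-[(E)-2-phenylethenyl]phenoxy]tri(propan-2-yl)silane | COc1c(CCl)c(O[Si](C(C)C)(C(C)C)C(C)C)cc(/C=C/c2ccccc2)c1CCl | intermediate
12 | 1-bromo-2-methylprop-1-ene | CC(C)=CBr | starting material
13 | [2-(chloromethyl)-3-methoxy-4-(3-methylbut-2-enyl)-5-[(E)-2-phenylethenyl]phenoxy]tri(propan-2-yl)silane | COc1c(CCl)c(O[Si](C(C)C)(C(C)C)C(C)C)cc(/C=C/c2ccccc2)c1CC=C(C)C | intermediate
14 | [4-(chloromethyl)-3-methoxy-2-(3-methylbut-2-enyl)-5-[(E)-2-phenylethenyl]phenoxy]tri(propan-2-yl)silane | COc1c(CC=C(C)C)c(O[Si](C(C)C)(C(C)C)C(C)C)cc(/C=C/c2ccccc2)c1CCl | intermediate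
15 | [3-methoxy-2,4-bis(3-methylbut-2-enyl)-5-[(E)-2-phenylethenyl]phenoxy]tri(propan-2-yl)silane | COc1c(CC=C(C)C)c(O[Si](C(C)C)(C(C)C)C(C)C)cc(/C=C/c2ccccc2)c1CC=C(C)C | intermediate
16 | chiricanine C, 3-methoxy-2,4-bis(3-methylbut-2-enyl)-5-[(E)-2-phenylethenyl]phenol | COc1c(CC=C(C)C)c(O)cc(/C=C/c2ccccc2)c1CC=C(C)C | target

Total step count: 8. Longest linear sequence: 8 steps (1 and 2 to 16).

Steps most likely to fail

Step 7. The benzylic radicals may dimerise to bibenzyl oligomers or be reduced to methyl groups. The coupling may also stall after the first prenyl group, at the site crowded by the silyl ether. The fallback sets out from 11 and 12 and returns at 15, and it separates reduction from bond formation. Zinc dust with LiCl in THF at 0 °C to rt inserts into both C–Cl bonds of 11 to give the bis(benzylic zinc chloride) F1. A Negishi coupling of this reagent with 12 under Pd(OAc)2 and SPhos in THF at rt then makes the same two CH2–CH bonds and delivers 15.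

Step 6. Each chloromethyl group has oxygen donors ortho or para to it. Ionisation during formation or work-up may therefore lead to hydrolysis or to Friedel–Crafts self-condensation at the one free ring position. The fallback sets out from 9 and returns at 15, and it replaces chloride by a much poorer leaving group. Diethyl chlorophosphate, Et3N and DMAP in CH2Cl2 convert 9 into the bis(diethyl phosphate) F2, which should tolerate chromatography and storage. Copper-catalysed substitution with commercial 2-methylprop-1-enylmagnesium bromide (CuBr·SMe2, THF, −30 °C to rt) then forms the same CH2–CH bonds in a polarity-matched way and gives 15.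

Step 2. Three processes may compete with the Dieckmann closure: conjugate addition at the styryl terminus (1,6, inter- or intramolecular), O-acylation to a 2-pyranone, and anionic oligomerisation of the enynoate. The fallback sets out from 4 and returns at 8, and it builds ring A before the stilbene.
- 3,3-Diethoxyprop-1-yne is lithiated (nBuLi, THF, −78 °C) and acylated with methyl chloroformate to give methyl 4,4-diethoxybut-2-ynoate F3.
- The same NaH-mediated annulation with 4, quenched with acetic acid, gives dimethyl 6-(diethoxymethyl)-2,4-dihydroxybenzene-1,3-dicarboxylate F4.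
- Silylation as in step 3 gives the 4-silyl ether F5, and Mitsunobu methylation as in step 4 gives the 2-methyl ether F6.
- Pyridinium tosylate in aqueous acetone unmasks the aldehyde, dimethyl 4-formyl-2-methoxy-6-[tri(propan-2-yl)silyloxy]benzene-1,3-dicarboxylate F7.
- A Horner–Wadsworth–Emmons olefination with diethyl benzylphosphonate (NaH, THF, 0 °C) installs the E alkene and gives 8.

Further compounds
F1 | step 7 | [3-methoxy-5-[(E)-2-phenylethenyl]-1-[tri(propan-2-yl)silyloxy]benzene-2,4-diyl]bis(methylene)bis(zinc chloride) | COc1c(C[Zn]Cl)c(O[Si](C(C)C)(C(C)C)C(C)C)cc(/C=C/c2ccccc2)c1C[Zn]Cl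
F2 | step 6 | bis(diethyl phosphate) of diol 9 | CCOP(=O)(OCC)OCc1c(OC)c(COP(=O)(OCC)OCC)c(O[Si](C(C)C)(C(C)C)C(C)C)cc1/C=C/c1ccccc1
F3 | step 2 | methyl 4,4-diethoxybut-2-ynoate | CCOC(OCC)C#CC(=O)OC
F4 | step 2 | dimethyl 6-(diethoxymethyl)-2,4-dihydroxybenzene-1,3-dicarboxylate | CCOC(OCC)c1cc(O)c(C(=O)OC)c(O)c1C(=O)OC
F5 | step 2 | dimethyl 6-(diethoxymethyl)-2-hydroxy-4-[tri(propan-2-yl)silyloxy]benzene-1,3-dicarboxylate | CCOC(OCC)c1cc(O[Si](C(C)C)(C(C)C)C(C)C)c(C(=O)OC)c(O)c1C(=O)OC
F6 | step 2 | dimethyl 6-(diethoxymethyl)-2-methoxy-4-[tri(propan-2-yl)silyloxy]benzene-1,3-dicarboxylate | CCOC(OCC)c1cc(O[Si](C(C)C)(C(C)C)C(C)C)c(C(=O)OC)c(OC)c1C(=O)OC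
F7 | step 2 | dimethyl 4-formyl-2-methoxy-6-[tri(propan-2-yl)silyloxy]benzene-1,3-dicarboxylate | O=Cc1cc(O[Si](C(C)C)(C(C)C)C(C)C)c(C(=O)OC)c(OC)c1C(=O)OC
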